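- At 8.00 h the blue run had 6.00 % of its charged free monomer outside chains, less than the 32.0 % of the ochre run. Both began with 37 mM of free monomer, but c(initiator) was 1.8 mM against 0.43 mM.

| flask | free monomer | initiator | remark | time |
|---|---|---|---|---|
| ochre | 37 mM | 0.43 mM | run made earlier |  |
| blue | 37 mM | 1.8 mM | run made earlier |  |
| amber | 50 mM | 0.74 mM | run made earlier |  |
| south-east | 80 mM | 2.0 mM |  | 10 h |
| south | 37 mM | 0.74 mM |  | 10 h |

- ochre (time / h: monomer in chains / %, free monomer / %): 0.500: 5, 93; 1.33: 17, 75; 3.00: 38, 41; 8.00: 68, 13
- blue (time / h: monomer in chains / %, free monomer / %): 0.833: 27, 61; 2.50: 67, 17; 5.00: 85, 5; 8.00: 94, 0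
- amber (time / h: monomer in chains / %, free monomer / %): 0.500: 3, 87; 1.33: 29, 56; 3.00: 52, 24; 8.00: 83, 8

(readings scatter by 2 percentage points)

- a reading or a percentage of monomer in chains counts all its forms, free or not
- a reading of free monomer is of its free form alone

* which one finishes higher in amount of monomer in chains, in percent of the free monomer charged ("neither" within 2 percentage points) (south-east / south / neither)
* amount of monomer in chains at the end, in percent of the free monomer charged, south-east
* amount of monomer in chains at the end, in percent of the free monomer charged, south

- I worked with the fraction left, not the fraction made. I called a run's clearing constant the logarithm of charged over not yet in chains, divided by the time. This gave 0.142 /h for ochre and 0.352 /h for blue.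
- The clearing power, an apparent order in initiator, is for two runs with the same free monomer charged, read at the same time, the logarithm of the ratio of their constants over the logarithm of the ratio of their initiators: 0.631.
- South has the free monomer of those runs, so I scaled up from ochre and got 0.201 /h, which gives 86.6 % in chains at 10 h.
- For south-east I scaled from blue and got 0.376 /h, which gives 97.7 %. Amber, with 50 mM of free monomer, cleared at 0.221 /h, a little faster than my figure for south, but I made no correction for the 80 mM in south-east.
- The forecast, on its own grounds, said south-east, with 97 % for south-east and 86 % for south. It held that “the rate scales roughly with the square root of initiator”, a power it read from free monomer, whereas mine came from chains.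
- The flask gave south-east, with 96.3 % for south-east and 88.7 % for south, so the forecast stood. Read back, these are clearing constants of 0.330 /h for south-east and 0.218 /h for south.

    2 initiator ⇌ resting dimer (K = 40000 /M, k = 0.0424 /M/s)
    free monomer + monomer in chains ⇌ idle adduct, settled at all times (K = 39.3 /M)
    free monomer + initiator → living end + monomer in chains (k = 0.0101 /M/s)
    free monomer + monomer in chains → side product (k = 6.02 × 10⁻⁵ /M/s)
    free monomer + living end → monomer in chains + living end, rate k5*[living end]*[free monomer] (k = 0.177 /M/s)

- In south-east at 1.17 h, the half-life of free monomer was 0.69 h by the living end's step into chains, far shorter than the 150 h by the step to side product. Side product in south-east stood at 1.07 % at 10.0 h.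
- The neighbour is south-east stopped at 2.5 h. Blue's constant at that time was 0.443 /h, higher than its late one, so I used it with the clearing power and got 69.4 % in chains. The computed flask gives 72.2 %.

The runs are simulated from invented constants.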